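## Structural features

The target is an achiral, linear hexamer of oxygenated benzene rings (A to F) held together only by five diaryl ether oxygens; it has no stereocentre, so no neighbouring stereocentres have to be related. Ring A is a phloroglucinol etherified through the oxygen on C2, rings B to E are 3,5-dihydroxy-1,4-phenylenedioxy units, and ring F is a pyrogallol whose C1 carries the ether oxygen para to the C4 hydroxyl. Each ether oxygen joins a crowded ring carbon (flanked by two oxygenated carbons) to a ring carbon flanked by two C–H positions. The fourteen free phenols, above all the pyrogallol ring F and the para-aryloxylated dihydroxy rings, are easily oxidised in air to quinones, so every hydroxyl should stay masked until the last step. The real difficulty is the repeated formation of diaryl ethers between a di-ortho-substituted phenolic oxygen and an electron-rich, non-activated aryl carbon, through intermediates that differ only by one repeat unit. The key step uses ring F: its oxygens on C1, C3 and C5 sit on alternate carbons like a triketide, and the extra oxygen on C4 lies on the carbon between C3 and C5. Cutting C3–C4 therefore opens ring F to a 3-aryloxy-5-oxohexenoate with a methoxy-bearing terminal carbon, which is the open form of a 4-aryloxy-6-(methoxymethyl)-2-pyranone.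

## Logic of the disconnections

20 to 19: the twelve O–CH3 bonds are cut. Methyl ethers are the only masks that survive copper coupling, alkoxide base and acid alike, and they come with the purchasable monomers. The gain is an air-stable, chromatographable penultimate compound; the demand is one exhaustive ether cleavage that leaves the five diaryl ether bonds intact.

19 to 17 (through 18): the C3–C4 bond of ring F is cut, which gives the open-chain keto ester 18, and 18 is folded back through its ester and C5 oxygen into the lactone 17. This replaces the sixth aryl ring by a six-carbon chain that can be made from simple acyclic pieces and removes the last aryl–oxygen coupling. The forward step needs alkoxide attack at the lactone carbonyl rather than at the aryloxy-bearing C4, and C-acylation by the methoxy-bearing carbon rather than return to the lactone.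

17 to 16 and 5: the bond between the ring E oxygen and pyranone C4 is cut. C4 is the beta-carbon of a vinylogous acyl halide, so the crowded phenoxide can be attached by addition–elimination without a metal. Bromide is chosen as the leaving group because a sulfonate would offer a second electrophilic centre at sulfur. The demand is attack at C4 rather than at C2 or C6 of 5.

5 to 4, 4 to 3, 3 to 1 and 2: the C–Br bond, then the lactone C–O bond, then the C4–C5 bond of the hexanoate chain are cut. This leads back to two purchasable esters. The forward acylation needs the dianion of 1 to react at its terminal carbon, and an ester (2) is used as acyl donor so that O-acylation and double acylation are excluded.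

16 to 14 and 7, 14 to 12 and 7, 12 to 10 and 7, 10 to 8 and 7 (each through a methoxymethyl ether: 15, 13, 11, 9): in each case the bond between the crowded phenolic oxygen and the unsubstituted carbon of the next ring is cut. One monomer serves four times, and every cycle returns a phenol with the same local environment. The demand is a copper-catalysed coupling that tolerates a di-ortho-substituted phenol and an electron-rich aryl bromide, and a phenol mask that survives the coupling base but falls to acid.

7 to 6: the O–CH2OCH3 bond is cut, so that the bromophenol monomer cannot couple with itself.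

## Other disconnections considered

Alternative 1: The cut lies in ring A at C2–C3 and C5–C6. C1 and its two neighbours come from the aryloxymalonate A2 of the ring B–F pentamer, and C3–C4–C5 from dimethyl 3-oxopentanedioate A1. In the forward step the bis-enolate of A1 is acylated at both alpha-carbons by the two ester groups of A2, closing ring A as the phloroglucinol diester A3. Saponification, double decarboxylation and demethylation would follow.
- In its favour: both C–C bonds are made by doubly stabilised carbanions in a classical condensation type, which is better than the singly stabilised carbanion of the chosen plan. A2 is made by O-alkylating an unhindered phenoxide, which is easier than step 9. Ring A arrives with free hydroxyls, so three fewer methyl ethers remain.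
- Against it: A2 has an acidic methine, and once it is deprotonated its esters are poor acyl acceptors, while A1 tends to self-condense. The two ester groups of A3 are not in the target and must be removed on an oxidisable phloroglucinol. The pentamer must carry its free phenol at the unhindered end, which needs a second, orthogonal terminal mask and one more monomer.
- Comparison: on structure the two plans are equal, since each builds a terminal ring on a pentamer after four ether couplings. On mechanism the alternative has the better nucleophile but the worse electrophile and needs two intermolecular acylations, whereas the chosen plan needs one intramolecular closure with preset geometry. On step economy the alternative is about two steps longer.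

Alternative 2: The cut lies in the central ring C at C2–C3 and C1–C6. In the forward step the ring A–B ethynyl ether A4 is heated with the 4-aryloxy-3-ethoxycyclobutenone A5 that carries rings D–F. Ring opening to a vinylketene, [2+2] addition to the ynol ether, a second four-electron opening and a six-electron closure give the hexamer A6 with a free C3 phenol and a C5 ethyl ether on ring C.
- In its favour: this is the most convergent plan, with a two-ring and a three-ring arm, only three copper couplings and a shorter longest linear sequence; on convergence it is better than the chosen plan. The pericyclic cascade needs no base, so no aryloxide can be displaced, and the regiochemistry follows from the polarity of the ynol ether.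
- Against it: aryl ethynyl ethers are thermally labile, while the 3-ethoxy group stabilises the cyclobutenone and pushes the ring opening to higher temperature, so the two partners have opposed thermal needs. Both partners carry bulky aryloxy groups at the reacting carbons, and each needs two or three extra steps of sensitive chemistry.
- Comparison: on structure the alternative is better (central cut). On mechanism it is cleaner in principle but rests on two fragile reagents, against one base-mediated isomerisation of a stable lactone. On total step count the two are about equal.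

Alternative 3: The cut is at the C3–O and C5–O bonds of rings A to E. All ten hydroxyls of these rings are carried as formyl groups, which activate the flanked ring carbon for metal-free nucleophilic aromatic substitution during chain assembly. In the forward step a peracid converts the decaaldehyde A7 into the decaformate A8 by tenfold Baeyer–Villiger aryl migration. Methanolysis and cleavage of only four methyl ethers would finish the synthesis.
- In its favour: the ether-forming steps use doubly activated aryl halides and need no copper, which is better than steps 5 to 8. Ten oxygens are introduced in one operation and the final ether cleavage is much lighter, which is also better.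
- Against it: each ring carries two formyl groups meta to each other, so the first oxidation must occur on an electron-poor ring where hydrogen migration to the acid competes. Formates that hydrolyse early expose electron-rich phenols to the peracid. Ten events must all go the same way in one molecule. The monomers carry a phenol and an activated halide together and need protection.
- Comparison: on structure it is equal (linear iteration). On mechanism it is stronger in the coupling steps and weaker in the key step. On step economy it is similar or slightly shorter, but with a much higher demand on per-site selectivity than the single ring closure of the chosen plan.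

Key step: step 10

Remark on the chemistry: the open-chain ester formed from the lactone is the (2E) isomer by the sequence rules (ester and C4 methylene cis), and the ring closure is of the enolendo type; the connectivities of 17 and 19 match the target and are kept.

## Route

Step 1
Reactants: 1 methyl acetoacetate; 2 methyl methoxyacetate
Product: 3 methyl 6-methoxy-3,5-dioxohexanoate
Conditions: 1 (2.2 equiv), NaH then n-BuLi, THF, 0 °C; 2 (1 equiv), 0 °C to rt; aq. HCl
Reagents that add atoms: none
Why: Claisen-type gamma-acylation of the acetoacetate dianion, whose terminal carbanion is the more nucleophilic site; the excess dianion takes up the more acidic product. An ester is used as acyl donor because, unlike the acid chloride, it cannot O-acylate or acylate twice.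

Step 2
Reactants: 3 methyl 6-methoxy-3,5-dioxohexanoate
Product: 4 4-hydroxy-6-(methoxymethyl)-2H-pyran-2-one
Conditions: DBU, toluene, 80 °C; aq. HCl
Reagents that add atoms: none
Why: Base-promoted lactonisation of a 3,5-dioxo ester: the C5 enolate oxygen attacks the ester carbonyl (6-exo-trig) and methanol is lost, a standard entry to 6-substituted 4-hydroxy-2-pyranones.

Step 3
Reactants: 4 4-hydroxy-6-(methoxymethyl)-2H-pyran-2-one
Product: 5 4-bromo-6-(methoxymethyl)-2H-pyran-2-one
Conditions: (COBr)2, DMF (cat.), CH2Cl2, 0 °C to rt
Reagents that add atoms: oxalyl bromide, O=C(Br)C(=O)Br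
Why: Vilsmeier-type deoxybromination of a vinylogous acid: the bromoiminium salt activates the 4-oxygen and bromide displaces it by addition–elimination at C4. The conditions are mild enough to leave the methyl ether alone.

Step 4
Reactants: 6 4-bromo-2,6-dimethoxyphenol
Product: 7 5-bromo-1,3-dimethoxy-2-(methoxymethoxy)benzene
Conditions: MOMCl, i-Pr2NEt, CH2Cl2, 0 °C to rt
Reagents that add atoms: chloromethyl methyl ether, COCCl
Why: Williamson-type O-alkylation gives a methoxymethyl ether that withstands the basic copper coupling and is cleaved by acid without touching aryl methyl or diaryl ethers; it stops the monomer from coupling with itself.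

Step 5
Reactants: 8 2,4,6-trimethoxyphenol; 7 5-bromo-1,3-dimethoxy-2-(methoxymethoxy)benzene
Product: 10 2,6-dimethoxy-4-(2,4,6-trimethoxyphenoxy)phenol, via dimer methoxymethyl ether 9 (not isolated)
Conditions: CuI (10 mol%), picolinic acid (20 mol%), K3PO4, DMSO, 100 °C, Ar; extractive removal of DMSO and salts; crude, HCl, MeOH, 50 °C, Ar
Reagents that add atoms: none
Why: Ullmann-type diaryl ether coupling with CuI and picolinic acid, a system suited to di-ortho-substituted phenols; the bromide of 7 has no ortho substituent. DMSO and bromide are washed out before acidification, because acid, bromide and DMSO together would brominate the electron-rich rings; acid-catalysed acetal exchange with methanol then frees the next 2,6-dimethoxyphenol.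

Step 6
Reactants: 10 2,6-dimethoxy-4-(2,4,6-trimethoxyphenoxy)phenol; 7 5-bromo-1,3-dimethoxy-2-(methoxymethoxy)benzene
Product: 12 4-[2,6-dimethoxy-4-(2,4,6-trimethoxyphenoxy)phenoxy]-2,6-dimethoxyphenol (ring A–C trimer phenol), via trimer methoxymethyl ether 11 (not isolated)
Conditions: CuI (10 mol%), picolinic acid (20 mol%), K3PO4, DMSO, 100 °C, Ar; extractive removal of DMSO and salts; crude, HCl, MeOH, 50 °C, Ar
Reagents that add atoms: none
Why: Same Ullmann coupling and acetal cleavage as in step 5; the reacting phenol has the same local environment, only the remote chain is longer.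

Step 7
Reactants: 12 ring A–C trimer phenol; 7 5-bromo-1,3-dimethoxy-2-(methoxymethoxy)benzene
Product: 14 ring A–D tetramer phenol (homologue of 12 with one more 3,5-dimethoxy-1,4-phenylenedioxy unit; OH on ring D C4 between two methoxy groups), via tetramer methoxymethyl ether 13 (not isolated)
Conditions: CuI (10 mol%), picolinic acid (20 mol%), K3PO4, DMSO, 100 °C, Ar; extractive removal of DMSO and salts; crude, HCl, MeOH, 50 °C, Ar
Reagents that add atoms: none
Why: Third cycle of the Ullmann coupling and acid acetal cleavage, on the same type of phenol and the same bromide.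

Step 8
Reactants: 14 ring A–D tetramer phenol; 7 5-bromo-1,3-dimethoxy-2-(methoxymethoxy)benzene
Product: 16 ring A–E pentamer phenol (homologue of 14 with one more unit; OH on ring E C4 between two methoxy groups), via pentamer methoxymethyl ether 15 (not isolated)
Conditions: CuI (15 mol%), picolinic acid (30 mol%), K3PO4, DMSO, 100 °C, Ar; extractive removal of DMSO and salts; crude, HCl, MeOH/THF, 50 °C, Ar
Reagents that add atoms: none
Why: Fourth cycle of the Ullmann coupling and acetal cleavage; THF is added in the acid stage to keep the larger ether in solution.

Step 9
Reactants: 16 ring A–E pentamer phenol; 5 4-bromo-6-(methoxymethyl)-2H-pyran-2-one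
Product: 17 4-(pentamer-oxy)-6-(methoxymethyl)-2H-pyran-2-one (ring E oxygen bonded to pyranone C4)
Conditions: Cs2CO3, dry DMF, 25–40 °C, Ar
Reagents that add atoms: none
Why: Addition–elimination (vinylogous acyl substitution) of the phenoxide at C4 of the 4-bromo-2-pyranone, a reaction known for phenols with 4-bromo-6-methyl-2-pyranone. Bromide offers only C4 for productive attack, whereas a sulfonate would also invite the hard phenoxide to attack at sulfur.

Step 10
Reactants: 17 4-(pentamer-oxy)-6-(methoxymethyl)-2H-pyran-2-one
Product: 19 5-(pentamer-oxy)-2-methoxybenzene-1,3-diol (hexamer, ring F as 3,5-dihydroxy-4-methoxyphenyl ether), via ring-opened keto ester 18 (not isolated)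
Conditions: Mg(OMe)2 (6 equiv), MeOH/THF 3:1, 65 °C, Ar, ca. 0.02 M; then 1 M HCl
Reagents that add atoms: none
Why: Proposed new method: methoxide from Mg(OMe)2 adds to the lactone carbonyl (pyranone C2) and the ring opens to the magnesium enolate of 18, in which the ester and the C4 methylene stay cis on the C2=C3 double bond (2E) because they were ring neighbours. Reversible enolisation towards the methoxy-bearing chain carbon C6 lets that carbon attack the ester carbonyl, forming the ring F C3–C4 bond; loss of methoxide and two enolisations give the 2-methoxyresorcinol, which leaves all equilibria as its magnesium phenoxide. The closest known reaction type is the Mg(OMe)2-induced opening of 4-methoxy-2-pyranones followed by Claisen recyclisation of the polyketide ester to phloroglucinol and resorcinol ethers; new here are the 4-aryloxy group and the alpha-alkoxy ketone carbanion as nucleophile. Ring F closes in a 6-(enolendo)-exo-trig mode, since the enolate C5=C6 bond lies inside the new ring and the ester C=O outside it. No stereocentre is formed, and the alkene geometry needed for closure is inherited from the lactone. The step needs methoxide to attack pyranone C2 rather than C4 (which would expel the pentamer phenoxide), and C-acylation at C6 rather than return to the lactone by O-acylation. The two ortho methoxy groups of ring E screen C4, and magnesium bound to the lactone carbonyl activates C2 while keeping free methoxide low. A five-membered magnesium chelate between the C5 ketone oxygen and the C6 methoxy oxygen acidifies the C6 hydrogens, and O-acylation is reversible whereas aromatisation is not.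

Step 11
Reactants: 19 5-(pentamer-oxy)-2-methoxybenzene-1,3-diol
Product: 20 CNP0187343.0 (fully deprotected hexamer, fourteen free hydroxyls)
Conditions: BBr3 (ca. 30 equiv), CH2Cl2, −78 °C to rt, Ar; MeOH quench, evaporation; reversed-phase or Sephadex LH-20 purification under Ar
Reagents that add atoms: none
Why: Lewis acid-mediated cleavage of aryl methyl ethers: each ArO–CH3 oxygen binds boron and bromide attacks the methyl carbon (SN2). The diaryl ether bonds offer no sp3 carbon and survive; methanolysis of the aryl borates releases the phenols.

## Compound list

1 | methyl acetoacetate | COC(=O)CC(C)=O | starting material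
2 | methyl methoxyacetate | COCC(=O)OC | starting material
3 | methyl 6-methoxy-3,5-dioxohexanoate | COCC(=O)CC(=O)CC(=O)OC | intermediate
4 | 4-hydroxy-6-(methoxymethyl)-2H-pyran-2-one | COCC1=CC(O)=CC(=O)O1 | intermediate
5 | 4-bromo-6-(methoxymethyl)-2H-pyran-2-one | COCC1=CC(Br)=CC(=O)O1 | intermediate
6 | 4-bromo-2,6-dimethoxyphenol | COc1cc(Br)cc(OC)c1O | starting material
7 | 5-bromo-1,3-dimethoxy-2-(methoxymethoxy)benzene | COCOc1c(OC)cc(Br)cc1OC | intermediate
8 | 2,4,6-trimethoxyphenol | COc1cc(OC)c(O)c(OC)c1 | starting material
9 | 2-[3,5-dimethoxy-4-(methoxymethoxy)phenoxy]-1,3,5-trimethoxybenzene (dimer methoxymethyl ether) | COc1cc(OC)c(Oc2cc(OC)c(OCOC)c(OC)c2)c(OC)c1 | intermediate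
10 | 2,6-dimethoxy-4-(2,4,6-trimethoxyphenoxy)phenol (ring A–B dimer phenol) | COc1cc(OC)c(Oc2cc(OC)c(O)c(OC)c2)c(OC)c1 | intermediate
11 | ring A–C trimer methoxymethyl ether | COc1cc(OC)c(Oc2cc(OC)c(Oc3cc(OC)c(OCOC)c(OC)c3)c(OC)c2)c(OC)c1 | intermediate
12 | 4-[2,6-dimethoxy-4-(2,4,6-trimethoxyphenoxy)phenoxy]-2,6-dimethoxyphenol (ring A–C trimer phenol) | COc1cc(OC)c(Oc2cc(OC)c(Oc3cc(OC)c(O)c(OC)c3)c(OC)c2)c(OC)c1 | intermediate
13 | ring A–D tetramer methoxymethyl ether | COc1cc(OC)c(Oc2cc(OC)c(Oc3cc(OC)c(Oc4cc(OC)c(OCOC)c(OC)c4)c(OC)c3)c(OC)c2)c(OC)c1 | intermediate
14 | ring A–D tetramer phenol | COc1cc(OC)c(Oc2cc(OC)c(Oc3cc(OC)c(Oc4cc(OC)c(O)c(OC)c4)c(OC)c3)c(OC)c2)c(OC)c1 | intermediate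
15 | ring A–E pentamer methoxymethyl ether | COc1cc(OC)c(Oc2cc(OC)c(Oc3cc(OC)c(Oc4cc(OC)c(Oc5cc(OC)c(OCOC)c(OC)c5)c(OC)c4)c(OC)c3)c(OC)c2)c(OC)c1 | intermediate
16 | ring A–E pentamer phenol | COc1cc(OC)c(Oc2cc(OC)c(Oc3cc(OC)c(Oc4cc(OC)c(Oc5cc(OC)c(O)c(OC)c5)c(OC)c4)c(OC)c3)c(OC)c2)c(OC)c1 | intermediate
17 | 4-(pentamer-oxy)-6-(methoxymethyl)-2H-pyran-2-one | COc1cc(OC)c(Oc2cc(OC)c(Oc3cc(OC)c(Oc4cc(OC)c(Oc5cc(OC)c(OC6=CC(=O)OC(COC)=C6)c(OC)c5)c(OC)c4)c(OC)c3)c(OC)c2)c(OC)c1 | intermediate
18 | methyl (2E)-6-methoxy-5-oxo-3-(pentamer-oxy)hex-2-enoate | COc1cc(OC)c(Oc2cc(OC)c(Oc3cc(OC)c(Oc4cc(OC)c(Oc5cc(OC)c(O/C(CC(=O)COC)=C/C(=O)OC)c(OC)c5)c(OC)c4)c(OC)c3)c(OC)c2)c(OC)c1 | intermediate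
19 | 5-(pentamer-oxy)-2-methoxybenzene-1,3-diol (hexamer, ring F 3,5-dihydroxy-4-methoxyphenyl) | COc1cc(OC)c(Oc2cc(OC)c(Oc3cc(OC)c(Oc4cc(OC)c(Oc5cc(OC)c(Oc6cc(O)c(OC)c(O)c6)c(OC)c5)c(OC)c4)c(OC)c3)c(OC)c2)c(OC)c1 | intermediate
20 | CNP0187343.0 | Oc1cc(O)c(Oc2cc(O)c(Oc3cc(O)c(Oc4cc(O)c(Oc5cc(O)c(Oc6cc(O)c(O)c(O)c6)c(O)c5)c(O)c4)c(O)c3)c(O)c2)c(O)c1 | target

## Step count and least certain steps

Total: 11 steps. Longest linear sequence: 8 steps (steps 4 to 11, from 6). The pyranone arm (steps 1 to 3) joins at step 9.

**Step 10 (key step).** The most likely failure is displacement of the pentamer aryloxide by methoxide, at pyranone C4 or at C3 of the open-chain ester. The second is stalling at the open-chain stage: the C6 carbanion is only singly stabilised and the ester is a deactivated vinylogous carbonate. Fallback with known chemistry: starting from 16, the same CuI/picolinic acid coupling as in steps 5 to 8, with purchased 5-bromo-1,2,3-trimethoxybenzene, would give the permethylated hexamer F1. Cleavage of its fifteen methyl ethers with BBr3 would then give the target, so the route is rejoined at 20.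

**Step 9.** Attack at C4 by the crowded phenoxide may be slow, which leaves time for base-induced degradation of the bromopyranone or for attack at C2 or C6. Fallback: starting from 16 and 5, a palladium-catalysed C–O cross-coupling (Pd(OAc)2, t-BuXPhos, K3PO4, toluene, 80 °C) would form the same bond by oxidative addition and reductive elimination instead of addition–elimination. 4-Halo-2-pyranones are established partners in palladium couplings. The route is rejoined at 17, and no new compound is made (entry F0).

**Step 8 (and likewise steps 5 to 7).** Oxidative addition to the electron-rich aryl bromide may be slow, with competing loss of bromine, and the electron-rich phenoxide may degrade oxidatively; both get worse as the chain grows. Fallback: starting from 14, metal-free nucleophilic aromatic substitution on purchasable 4-fluoro-2,6-dimethoxybenzaldehyde (K2CO3, DMF, 100 °C) would give the pentamer aldehyde F2. Baeyer–Villiger oxidation with mCPBA (CH2Cl2, NaHCO3) would give the pentamer aryl formate F3, and methanolysis (K2CO3, MeOH) would return to the route at 16.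

**Step 11.** Cleavage of twelve ethers may stop short and leave partly methylated mixtures, and the polyphenol may oxidise in air during isolation. Fallback: starting from 19, the crude product of the BBr3 reaction would be acetylated (Ac2O, pyridine) to the tetradecaacetate F4, which is stable and can be purified on silica. Acid methanolysis (HCl in MeOH, from AcCl, 0 °C to rt, Ar) would then release 20.

**Step 3.** The HBr formed may cleave the methoxymethyl side-chain ether, or bromination may occur elsewhere. Fallback: starting from 4, sulfonylation (TsCl, Et3N, CH2Cl2, 0 °C) would give 6-(methoxymethyl)-2-oxo-2H-pyran-4-yl 4-methylbenzenesulfonate F5. This would be used in place of 5 with 16 (Cs2CO3, DMF), and the route is rejoined at 17.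

## Further compounds

F1 | step 10 | permethylated hexamer (ring F as 3,4,5-trimethoxyphenyl ether) | COc1cc(OC)c(Oc2cc(OC)c(Oc3cc(OC)c(Oc4cc(OC)c(Oc5cc(OC)c(Oc6cc(OC)c(OC)c(OC)c6)c(OC)c5)c(OC)c4)c(OC)c3)c(OC)c2)c(OC)c1
F0 | step 9 | none | none
F2 | step 8 | ring A–E pentamer aldehyde (ring E as 4-formyl-3,5-dimethoxyphenyl ether) | COc1cc(OC)c(Oc2cc(OC)c(Oc3cc(OC)c(Oc4cc(OC)c(Oc5cc(OC)c(C=O)c(OC)c5)c(OC)c4)c(OC)c3)c(OC)c2)c(OC)c1
F3 | step 8 | ring A–E pentamer aryl formate | COc1cc(OC)c(Oc2cc(OC)c(Oc3cc(OC)c(Oc4cc(OC)c(Oc5cc(OC)c(OC=O)c(OC)c5)c(OC)c4)c(OC)c3)c(OC)c2)c(OC)c1
F4 | step 11 | tetradecaacetate of the target | CC(=O)Oc1cc(OC(C)=O)c(Oc2cc(OC(C)=O)c(Oc3cc(OC(C)=O)c(Oc4cc(OC(C)=O)c(Oc5cc(OC(C)=O)c(Oc6cc(OC(C)=O)c(OC(C)=O)c(OC(C)=O)c6)c(OC(C)=O)c5)c(OC(C)=O)c4)c(OC(C)=O)c3)c(OC(C)=O)c2)c(OC(C)=O)c1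
F5 | step 3 | 6-(methoxymethyl)-2-oxo-2H-pyran-4-yl 4-methylbenzenesulfonate | COCC1=CC(OS(=O)(=O)c2ccc(C)cc2)=CC(=O)O1
A1 | alternative 1 | dimethyl 3-oxopentanedioate | COC(=O)CC(=O)CC(=O)OC
A2 | alternative 1 | dimethyl 2-(ring B–F pentamer-oxy)malonate | COC(=O)C(Oc1cc(OC)c(Oc2cc(OC)c(Oc3cc(OC)c(Oc4cc(OC)c(Oc5cc(OC)c(OC)c(OC)c5)c(OC)c4)c(OC)c3)c(OC)c2)c(OC)c1)C(=O)OC
A3 | alternative 1 | hexamer with ring A as dimethyl 2,4,6-trihydroxy-5-aryloxybenzene-1,3-dicarboxylate | COC(=O)c1c(O)c(C(=O)OC)c(O)c(Oc2cc(OC)c(Oc3cc(OC)c(Oc4cc(OC)c(Oc5cc(OC)c(Oc6cc(OC)c(OC)c(OC)c6)c(OC)c5)c(OC)c4)c(OC)c3)c(OC)c2)c1O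
A4 | alternative 2 | 2-[4-(ethynyloxy)-3,5-dimethoxyphenoxy]-1,3,5-trimethoxybenzene (ring A–B ethynyl ether) | COc1cc(OC)c(Oc2cc(OC)c(OC#C)c(OC)c2)c(OC)c1
A5 | alternative 2 | 3-ethoxy-4-(ring D–F trimer-oxy)cyclobut-2-en-1-one | CCOC1=CC(=O)C1Oc2cc(OC)c(Oc3cc(OC)c(Oc4cc(OC)c(OC)c(OC)c4)c(OC)c3)c(OC)c2
A6 | alternative 2 | hexamer with ring C as 3-hydroxy-5-ethoxy unit | COc1cc(OC)c(Oc2cc(OC)c(Oc3cc(O)c(Oc4cc(OC)c(Oc5cc(OC)c(Oc6cc(OC)c(OC)c(OC)c6)c(OC)c5)c(OC)c4)c(OCC)c3)c(OC)c2)c(OC)c1
A7 | alternative 3 | hexamer decaaldehyde | COc1cc(C=O)c(Oc2cc(C=O)c(Oc3cc(C=O)c(Oc4cc(C=O)c(Oc5cc(C=O)c(Oc6cc(OC)c(OC)c(OC)c6)c(C=O)c5)c(C=O)c4)c(C=O)c3)c(C=O)c2)c(C=O)c1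
A8 | alternative 3 | hexamer decaformate | COc1cc(OC=O)c(Oc2cc(OC=O)c(Oc3cc(OC=O)c(Oc4cc(OC=O)c(Oc5cc(OC=O)c(Oc6cc(OC)c(OC)c(OC)c6)c(OC=O)c5)c(OC=O)c4)c(OC=O)c3)c(OC=O)c2)c(OC=O)c1
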